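(Readings and results are calculated for substances that don't exist; noise was put on by code.)

Late in the south-east run, target read 86 % at 15.0 h with 6 % of substrate beside it, and 86 % at 20.0 h with 1 %, substrate being the limiting reagent against 3 equiv of partner. So I wanted to know how far through its charge each new flask would get by the end.

| flask | substrate | partner | initiator | remark | time |
|---|---|---|---|---|---|
| west | 0.020 M | 3 equiv | 0.52 mol% | run made earlier |  |
| south-east | 0.020 M | 3 equiv | 2.2 mol% | run made earlier |  |
| teal | 0.020 M | 3.00 equiv | 0.6 mol% |  | 30 h |
| grey | 0.020 M | 3.00 equiv | 1 mol% |  | 30 h |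
| blue | 0.020 M | 3.00 equiv | 1.5 mol% |  | 30 h |
| green | 0.020 M | 3.00 equiv | 2.5 mol% |  | 30 h |

- west (time / h: target / %, substrate / %): 1.00: 3, 95; 3.00: 14, 87; 6.00: 20, 75; 10.0: 32, 66; 12.0: 36, 58; 15.0: 44, 52; 20.0: 55, 32
- south-east (time / h: target / %, substrate / %): 3.00: 23, 78; 6.00: 42, 58; 10.0: 63, 32; 12.0: 71, 22; 15.0: 86, 6; 20.0: 86, 1

(each reading ± 2 percentage points)

- the analysis behind the earlier runs scatters by 2 percentage points, standard deviation
- "hardly changes" means that all values lie within two and a half points (for a concentration: within two and a half percent of the largest)

* amount of target at the end, in percent of the substrate charged for teal, grey, blue, green, in this order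
* the course of these numbers from the first flask to the last (rises all the way / hardly changes / falls, then rises / falls all the way / rises, then falls)

I counted turnovers. West gave 30.9 h as its turnover time, the hours the straight fall of substrate needs to pass one whole charge; south-east gave 16.1 h. The loading rose 4.23 times between them and the turnover time shortened 1.92 times, close to the square root, 2.06, so I scaled by that root.

Teal looks like west, but west was stopped at 20.0 h, after 0.647 turnovers, with 32 % of its substrate left. Teal runs to 30 h, which makes 1.04 turnovers, further than west. South-east held 6 % at 0.933 turnovers and 1 % at 1.24. Between these, I reckoned about 4.24 % of substrate unused in teal, from readings that scatter by 2 percentage points.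

The forecast gave 81 %, 78 %, 76 % and 74 %, falls all the way: “The yield falls steadily with loading”. I differed on teal, since my leftover exceeds the 3 points it puts between teal and grey, so I expected a narrow rise first.

The flasks gave 74.4 %, 78.8 %, 76.6 % and 74.4 %: rises, then falls.

    initiator → 2 initiating radical (k = 5.40 × 10⁻⁷ s⁻¹)
    2 first chain carrier → ended chains (k = 7.00 × 10⁶ M⁻¹ s⁻¹)
    partner → decomposed reagent (k = 1.50 × 10⁻⁶ s⁻¹)
    substrate + initiating radical → capped initiator + first chain carrier (k = 1.00 × 10⁵ M⁻¹ s⁻¹)
    partner + first chain carrier ⇌ target + second chain carrier (K = 1.40, k = 1300 M⁻¹ s⁻¹)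
    target ⇌ isomer of the product (K = 2.60, k = 1.60 × 10⁻⁶ s⁻¹)
    target → over-reaction product (k = 2.00 × 10⁻⁶ s⁻¹)
    substrate + second chain carrier → released group + first chain carrier (k = 29000 M⁻¹ s⁻¹)

Teal ended at 74.4 % against the forecast's 81 %, and it still held 8.1 % of its substrate, more than the 4.24 % I had reckoned. Grey, scaled from the same turnover time, came out at 1.35 turnovers by my reckoning, past the 1.24 of the last south-east reading, and it ended with 0.029 % of its substrate.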